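A small charge of electrophile, 0.050 M in autumn against 0.150 M of nucleophile, is fed in over 5.0 min, and the feed adds 1.0 times the starting volume to the flask.

| flask | electrophile | nucleophile | free base | remark | time |
|---|---|---|---|---|---|
| west | 0.050 M (fed, over 5.0 min) | 0.22 M | 0.075 M | run made earlier; the fed solution adds 1.0 times the starting volume |  |
| south-east | 0.10 M (fed, over 5.0 min) | 0.15 M | 0.075 M | run made earlier; the fed solution adds 1.0 times the starting volume |  |
| autumn | 0.050 M (fed, over 5.0 min) | 0.150 M | 0.0750 M | the fed solution adds 1.0 times the starting volume | 15 min |
| summer | 0.050 M (fed, over 5.0 min) | 0.150 M | 0.170 M | the fed solution adds 1.0 times the starting volume | 15 min |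
| dawn | 0.050 M (fed, over 5.0 min) | 0.150 M | 0.110 M | the fed solution adds 1.0 times the starting volume | 15 min |

| run | time / min | electrophile / % | target / % |
|---|---|---|---|
| west | 0.250 | 6 | 0 |
| west | 0.417 | 6 | 0 |
| west | 0.833 | 18 | 0 |
| west | 1.50 | 26 | 4 |
| west | 3.00 | 49 | 5 |
| south-east | 0.250 | 4 | 0 |
| south-east | 0.417 | 6 | 0 |
| south-east | 0.833 | 15 | 2 |
| south-east | 1.50 | 27 | 3 |
| south-east | 3.00 | 54 | 6 |

(scatter of a reading: 1.5 percentage points)

- charges are per starting volume, the dose included; the dosed solution carries all of it
- percentages count the whole charge, also what has not yet gone in
- no earlier run changes the charge of free base; that part of a forecast is a guess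

1. part of the electrophile that has reacted at the end, autumn
2. part of the electrophile that has reacted at the end, summer
3. part of the electrophile that has reacted at the end, dawn
4. what raising the concentration of free base from its lowest to its highest value here does to the part of the electrophile that has reacted (changes below 5 percentage points count as none) (it rises / it falls / no change)

We reckon from the nucleophile concentration. With nucleophile in excess we take the electrophile as pseudo-first-order, its pace proportional to a nucleophile concentration that the feed dilutes. Early in the feed, the reacted fraction of the charge is then a single number, N, times the difference between x and the natural log of one plus x, where x is the fraction of the dosing time gone.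

The south-east run has autumn's nucleophile, and we assume its larger electrophile charge leaves percentages unchanged. At 3.00 min, x is 0.600 and target reads 6%. Fed minus remaining electrophile also gives 6.00%. So N is 0.462, the dosing time divided by the electrophile's lifetime at the starting nucleophile concentration, and it rests on a reading with a scatter of 1.5 percentage points.

Is one number enough? Scaled to the west nucleophile, N gives 8.80% at 3.00 min. The west readings, 5% and 11.0%, straddle it without proving it.

Since N is below one, electrophile gathers during the feed. Carrying N through the feed and the hold, where the pace is half the starting one, gives 45.1% reacted in autumn. N holds no free base, so we guess the same for summer and dawn.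

The forecast differs: 50% for autumn, 58% for dawn, 70% for summer, and its answer on raising the free base is that it rises. Of the base it says: “I guess it promotes the reaction, probably less than proportionally”.

The flasks give 53.3% for autumn, 53.4% for dawn and 53.4% for summer. Going from the lowest free base to the highest moves the answer by 0.052 points, which counts as no change.

    electrophile + nucleophile → acid set free + target (k = 0.700 L mol⁻¹ min⁻¹)
    nucleophile + acid set free ⇌ protonated nucleophile, settled at all times (K = 59000 L mol⁻¹)
    acid set free + free base ⇌ salt of the base, settled at all times (K = 3300 L mol⁻¹)
    free base ⇌ dormant form (K = 1.50, k = 0.180 min⁻¹)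
    acid set free + target → side product A (k = 3.00 L mol⁻¹ min⁻¹)
    electrophile + target → side product B (k = 3.10 L mol⁻¹ min⁻¹)

Our autumn figure stands 8.2 points low. In a neighbouring flask, which is autumn with 0.26 M of nucleophile, N scales to 0.800, and the same reckoning gives 64.4% reacted. That flask gives 72.9%, with 44.2% of the electrophile charged as target and 28.7% as side product B.

Readings and results stem from a simulated flask with constants of no real substance; scatter was added.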